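## Retrosynthetic overview

1. The target is a (2S)-7-hydroxyflavanone (rings A and C) whose aryl ring B carries a fused 2,2-dimethyldihydropyran ring D with a trans (3R,4S)-diol; locants O1, C2, C3, C4, C4a, C8, C8a below are those of the ring B/D chromane. The last disconnections are the two benzyl ethers and then the bond from C2 of ring C to ring B, made by catalyst-controlled asymmetric conjugate addition of a ring B/D arylboronate to 7-(benzyloxy)chromone (rings A and C bought intact).
2. Ring D is cut at O1–C2 and at C4a–C4. This gives a phenol with a single open ortho carbon, 2-(benzyloxy)-4-bromophenol, and the five-carbon epoxy aldehyde (S)-3,3-dimethyloxirane-2-carbaldehyde, made from 3-methylbut-2-en-1-ol by asymmetric epoxidation and oxidation.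
3. Enabling feature: in ring D, O1–C8a–C4a–C4(OH) is an ortho-hydroxybenzyl alcohol, that is, a phenolate ortho carbon added to an aldehyde. C3(OH)–C2(CH3)2–O1 is an epoxide opened by that phenol oxygen at a tertiary carbon that is not stereogenic. One chelated, strain-releasing annulation can therefore close ring D, bring C3 in from the reagent and set C4.
4. Ring order: ring D is the only ring constructed (key step, on the ring B phenol); rings A, B and C come from purchased arenes.

Key step: step 4

Assumption: the rhodium/chiral diene catalyst in step 7 is assumed to show the same facial sense on the chromone as on cyclic enones; if the (2R) epimer predominated, the mirror-image ligand would be used with the route otherwise unchanged.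

## Route

Step 1
Reactants: 1 3-methylbut-2-en-1-ol (prenol)
Product: 2 [(2R)-3,3-dimethyloxiran-2-yl]methanol
Conditions: Ti(OiPr)4 (5 mol%), D-(−)-diisopropyl tartrate (6 mol%), t-BuOOH (anhydrous), 4 Å MS, CH2Cl2, −20 °C; non-aqueous work-up, distillation
Reagents that add atoms: tert-butyl hydroperoxide, CC(C)(C)OO
Why: Sharpless asymmetric epoxidation of a primary allylic alcohol, in which the titanium–tartrate catalyst delivers oxygen to one face of the alkene and the D-(−)-tartrate ester is the enantiomer that should give the (R)-epoxy alcohol, setting the future C3.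

Step 2
Reactants: 2 [(2R)-3,3-dimethyloxiran-2-yl]methanol
Product: 3 (2S)-3,3-dimethyloxirane-2-carbaldehyde
Conditions: (n-Pr4N)RuO4 (5 mol%), N-methylmorpholine N-oxide, 4 Å MS, CH2Cl2, 0 °C to rt; short silica pad, concentrated cold and used at once as a CH2Cl2 solution
Reagents that add atoms: none
Why: Ley–Griffith oxidation stops at the aldehyde under neutral anhydrous conditions and leaves the epoxide stereocentre untouched (the descriptor changes from R to S only because the CIP priorities change).

Step 3
Reactants: 4 2-(benzyloxy)phenol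
Product: 5 2-(benzyloxy)-4-bromophenol
Conditions: N-bromosuccinimide (1.0 equiv), MeCN, 0 °C
Reagents that add atoms: N-bromosuccinimide, O=C1CCC(=O)N1Br
Why: Electrophilic aromatic bromination should go para to the free hydroxyl, the stronger donor, which installs the coupling handle and blocks the para position for the key step.

Step 4
Reactants: 5 2-(benzyloxy)-4-bromophenol; 3 (2S)-3,3-dimethyloxirane-2-carbaldehyde
Product: 8 (3R,4S)-8-(benzyloxy)-6-bromo-2,2-dimethyl-3,4-dihydro-2H-chromene-3,4-diol, via magnesium bis(phenolate) 6 (not isolated), via syn epoxy alcohol adduct 7 (not isolated)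
Conditions: n-Bu2Mg (0.55 equiv), toluene, 0 °C; then 3 (1.2 equiv), CH2Cl2, −30 °C to rt; then Ti(OiPr)4 (1.2 equiv), rt to 40 °C; aqueous work-up
Reagents that add atoms: none
Why: Proposed new method: the halide-free magnesium bis(phenolate) 6 binds aldehyde 3 through its carbonyl and epoxide oxygens and its only free ortho carbon adds to the carbonyl carbon in a six-membered cyclic transition state (C4a–C4 bond) to give adduct 7, after which Ti(OiPr)4 activates the epoxy alkoxide so that the phenoxide oxygen opens the strained epoxide at its tertiary carbon (O1–C2 bond), a 6-endo-tet closure of ring D driven by release of the epoxide strain. The closest known reactions are the ortho-specific hydroxyalkylation of magnesium phenolates with aldehydes (the aldehyde counterpart of the Casiraghi–Skattebøl ortho-formylation) and the titanium-mediated C3-selective opening of 2,3-epoxy alcohols, and their union on an α,β-epoxy aldehyde in one flask is the new element. C3 comes from 3 unchanged because its C–O bond is never broken, and inversion at C2 is without consequence because C2 carries two methyl groups. C4 is set in the addition: in the chelate (Cram-chelate model) the phenolate carbon attacks the carbonyl face remote from the epoxide carbon that bears the cis methyl group, which should give the syn adduct and, after closure through a chair with both oxygens equatorial, the trans (3R,4S)-diol. Regioselectivity rests on the magnesium template together with the benzyloxy group on one ortho carbon and bromine on the para carbon; 6-endo over 5-exo opening rests on the tertiary, cation-stabilising C2 and on the deactivating C4–O bond next to C3; the absence of halide avoids halohydrin formation.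

Step 5
Reactants: 8 (3R,4S)-8-(benzyloxy)-6-bromo-2,2-dimethyl-3,4-dihydro-2H-chromene-3,4-diol
Product: 9 (3R,4S)-8-(benzyloxy)-2,2-dimethyl-6-(4,4,5,5-tetramethyl-1,3,2-dioxaborolan-2-yl)-3,4-dihydro-2H-chromene-3,4-diol
Conditions: Pd(dppf)Cl2 (3 mol%), bis(pinacolato)diboron (1.2 equiv), KOAc (3 equiv), 1,4-dioxane, 85 °C
Reagents that add atoms: bis(pinacolato)diboron, CC1(C)OB(OC1(C)C)B1OC(C)(C)C(C)(C)O1
Why: Miyaura borylation through zerovalent palladium with KOAc tolerates free hydroxyl groups and benzyl ethers and touches no stereocentre.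

Step 6
Reactants: 10 7-hydroxy-4H-chromen-4-one (7-hydroxychromone)
Product: 11 7-(benzyloxy)-4H-chromen-4-one
Conditions: BnBr (1.1 equiv), K2CO3 (1.0 equiv), DMF, rt
Reagents that add atoms: benzyl bromide, BrCc1ccccc1
Why: Williamson ether synthesis on the acidic 7-hydroxyl under mild carbonate conditions that leave the chromone ring intact.

Step 7
Reactants: 9 (3R,4S)-8-(benzyloxy)-2,2-dimethyl-6-(4,4,5,5-tetramethyl-1,3,2-dioxaborolan-2-yl)-3,4-dihydro-2H-chromene-3,4-diol; 11 7-(benzyloxy)-4H-chromen-4-one
Product: 12 (2S)-7-(benzyloxy)-2-[(3R,4S)-8-(benzyloxy)-3,4-dihydroxy-2,2-dimethyl-3,4-dihydro-2H-chromen-6-yl]-2,3-dihydro-4H-chromen-4-one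
Conditions: [RhCl(C2H4)2]2 (2.5 mol%), (1S,4S)-2,5-diphenylbicyclo[2.2.2]octa-2,5-diene (5.5 mol%), KOH (0.1 equiv), 1,4-dioxane/H2O 10:1, 30 °C; 11 in slight excess
Reagents that add atoms: none
Why: Hayashi–Miyaura asymmetric 1,4-addition of an arylboron reagent to a chromone, in which the diene-bound arylrhodium adds to one enantioface of the C2=C3 bond of ring C and sets C2 under catalyst control while the remote free diol and both benzyl ethers are inert; any material from the minor enantiomer of 2 becomes a diastereomer here and should be removable by chromatography.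

Step 8
Reactants: 12 (2S)-7-(benzyloxy)-2-[(3R,4S)-8-(benzyloxy)-3,4-dihydroxy-2,2-dimethyl-3,4-dihydro-2H-chromen-6-yl]-2,3-dihydro-4H-chromen-4-one
Product: 13 (2S)-7-hydroxy-2-[(3R,4S)-3,4,8-trihydroxy-2,2-dimethyl-3,4-dihydro-2H-chromen-6-yl]-2,3-dihydro-4H-chromen-4-one (CNP0281318.3)
Conditions: H2 (1 atm), 10% Pd/C, EtOAc, rt; stopped as soon as 12 is consumed
Reagents that add atoms: none
Why: Hydrogenolysis of the two aryl benzyl ethers over Pd/C under neutral conditions should be much faster than cleavage of the secondary benzylic C4–OH or reduction of the aryl ketone, and it involves neither acid nor base, so all three stereocentres stay as set.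

## Compound list

1 | 3-methylbut-2-en-1-ol (prenol) | CC(C)=CCO | starting material
2 | [(2R)-3,3-dimethyloxiran-2-yl]methanol | OC[C@H]1OC1(C)C | intermediate
3 | (2S)-3,3-dimethyloxirane-2-carbaldehyde | O=C[C@H]1OC1(C)C | intermediate
4 | 2-(benzyloxy)phenol | Oc1ccccc1OCc1ccccc1 | starting material
5 | 2-(benzyloxy)-4-bromophenol | Oc1ccc(Br)cc1OCc1ccccc1 | intermediate
6 | magnesium bis[2-(benzyloxy)-4-bromophenolate], formed in the flask | [Mg+2].[O-]c1ccc(Br)cc1OCc1ccccc1.[O-]c1ccc(Br)cc1OCc1ccccc1 | intermediate
7 | 2-(benzyloxy)-4-bromo-6-{(S)-[(2R)-3,3-dimethyloxiran-2-yl](hydroxy)methyl}phenol, the syn adduct, present in the flask as its magnesium salt | Oc1c(OCc2ccccc2)cc(Br)cc1[C@H](O)[C@H]1OC1(C)C | intermediate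
8 | (3R,4S)-8-(benzyloxy)-6-bromo-2,2-dimethyl-3,4-dihydro-2H-chromene-3,4-diol (trans-diol) | CC1(C)Oc2c(OCc3ccccc3)cc(Br)cc2[C@H](O)[C@H]1O | intermediate
9 | (3R,4S)-8-(benzyloxy)-2,2-dimethyl-6-(4,4,5,5-tetramethyl-1,3,2-dioxaborolan-2-yl)-3,4-dihydro-2H-chromene-3,4-diol | CC1(C)Oc2c(OCc3ccccc3)cc(B3OC(C)(C)C(C)(C)O3)cc2[C@H](O)[C@H]1O | intermediate
10 | 7-hydroxy-4H-chromen-4-one | O=c1ccoc2cc(O)ccc12 | starting material
11 | 7-(benzyloxy)-4H-chromen-4-one | O=c1ccoc2cc(OCc3ccccc3)ccc12 | intermediate
12 | (2S)-7-(benzyloxy)-2-[(3R,4S)-8-(benzyloxy)-3,4-dihydroxy-2,2-dimethyl-3,4-dihydro-2H-chromen-6-yl]-2,3-dihydro-4H-chromen-4-one | CC1(C)Oc2c(OCc3ccccc3)cc([C@@H]3CC(=O)c4ccc(OCc5ccccc5)cc4O3)cc2[C@H](O)[C@H]1O | intermediate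
13 | (2S)-7-hydroxy-2-[(3R,4S)-3,4,8-trihydroxy-2,2-dimethyl-3,4-dihydro-2H-chromen-6-yl]-2,3-dihydro-4H-chromen-4-one | CC1(C)Oc2c(O)cc([C@@H]3CC(=O)c4ccc(O)cc4O3)cc2[C@H](O)[C@H]1O | target

## Summary and risks

Total step count: 8. Longest linear sequence: 6 steps (steps 1, 2, 4, 5, 7, 8).

Steps most likely to fail:

1. Step 4 (proposed new method). The addition may run through the non-chelated, dipole-minimised conformer of the epoxy aldehyde, which reverses the facial selectivity and leads to the cis-diol; the epoxide may open in the 5-exo mode; or the epoxy aldehyde may rearrange under Lewis acid before the C–C bond forms. The fallback uses known chemistry, sets out from 5 and comes back at 8. Phenol 5 is condensed with 3-methylbut-2-enal (CC(C)=CC=O) under PhB(OH)2 and AcOH in refluxing toluene with removal of water. Ortho-addition to the aldehyde, loss of water to an ortho-quinone methide and oxa-6π-electrocyclisation form the same two ring D bonds and give 8-(benzyloxy)-6-bromo-2,2-dimethyl-2H-chromene F1. Jacobsen–Katsuki epoxidation with (R,R)-[N,N'-bis(3,5-di-tert-butylsalicylidene)-1,2-cyclohexanediaminato]MnCl, NaOCl and 4-phenylpyridine N-oxide in CH2Cl2 at 0 °C is expected to give (3R,4R)-8-(benzyloxy)-6-bromo-3,4-epoxy-2,2-dimethylchromane F2; the mirror-image catalyst would be used if the sense were opposite. Dilute HClO4 in aqueous THF at 0 °C should then open the epoxide at the benzylic C4 with inversion to give trans-diol 8.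

2. Step 7. The electron-rich boronate may protodeboronate before transmetalation, or the C2 configuration may erode through base-induced retro-oxa-Michael opening of ring C. The fallback sets out from 8 and comes back at 12. Reductive carbonylation of 8 (Pd(OAc)2, di(1-adamantyl)-n-butylphosphine, CO/H2, TMEDA, toluene, 100 °C) gives (3R,4S)-8-(benzyloxy)-3,4-dihydroxy-2,2-dimethyl-3,4-dihydro-2H-chromene-6-carbaldehyde F3. Claisen–Schmidt condensation with commercial 1-[4-(benzyloxy)-2-hydroxyphenyl]ethanone (CC(=O)c1ccc(OCc2ccccc2)cc1O; KOH, EtOH, rt) gives (E)-1-[4-(benzyloxy)-2-hydroxyphenyl]-3-[(3R,4S)-8-(benzyloxy)-3,4-dihydroxy-2,2-dimethyl-3,4-dihydro-2H-chromen-6-yl]prop-2-en-1-one F4. NaOAc in refluxing EtOH closes ring C by intramolecular oxa-Michael addition to a mixture of 12 and its C2 epimer, (2R)-7-(benzyloxy)-2-[(3R,4S)-8-(benzyloxy)-3,4-dihydroxy-2,2-dimethyl-3,4-dihydro-2H-chromen-6-yl]-2,3-dihydro-4H-chromen-4-one F5. Because ring D is enantiopure these are diastereomers, to be separated by preparative HPLC; the (2R) epimer is recycled by re-equilibration through F4.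

3. Step 8. Over-reduction may compete with O-debenzylation, as hydrogenolysis of the benzylic C4–O bond or reduction of the aryl ketone. The fallback sets out from 12 and comes back at 13. The benzyl ethers are cleaved without hydrogen by BCl3 and pentamethylbenzene in CH2Cl2 at −78 °C, the benzyl cations being trapped by the arene, with a cold aqueous NaHCO3 quench to keep the C4 carbinol from ionising. It makes no new compound (entry none F0).

## Further compounds

F1 | step 4 | 8-(benzyloxy)-6-bromo-2,2-dimethyl-2H-chromene | CC1(C)C=Cc2cc(Br)cc(OCc3ccccc3)c2O1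
F2 | step 4 | (3R,4R)-8-(benzyloxy)-6-bromo-3,4-epoxy-2,2-dimethylchromane | CC1(C)Oc2c(OCc3ccccc3)cc(Br)cc2[C@H]2O[C@@H]12
F3 | step 7 | (3R,4S)-8-(benzyloxy)-3,4-dihydroxy-2,2-dimethyl-3,4-dihydro-2H-chromene-6-carbaldehyde | CC1(C)Oc2c(OCc3ccccc3)cc(C=O)cc2[C@H](O)[C@H]1O
F4 | step 7 | (E)-1-[4-(benzyloxy)-2-hydroxyphenyl]-3-[(3R,4S)-8-(benzyloxy)-3,4-dihydroxy-2,2-dimethyl-3,4-dihydro-2H-chromen-6-yl]prop-2-en-1-one | CC1(C)Oc2c(OCc3ccccc3)cc(/C=C/C(=O)c3ccc(OCc4ccccc4)cc3O)cc2[C@H](O)[C@H]1O
F5 | step 7 | (2R)-7-(benzyloxy)-2-[(3R,4S)-8-(benzyloxy)-3,4-dihydroxy-2,2-dimethyl-3,4-dihydro-2H-chromen-6-yl]-2,3-dihydro-4H-chromen-4-one | CC1(C)Oc2c(OCc3ccccc3)cc([C@H]3CC(=O)c4ccc(OCc5ccccc5)cc4O3)cc2[C@H](O)[C@H]1O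
F0 | step 8 | none | none
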